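**Retrosynthetic overview**
1. Target 21 ⇐ diol acid 18: the last step forms the C14–O bond by a singlet-oxygen ene reaction (the alkene moves to C13=C16) and dehydrates the hydroperoxide to the ketone.
2. 18 ⇐ isocupressic acid 16 by Markovnikov hydration of the 8(17)-alkene, which forms the C8–O bond and sets the 8α-OH centre; 16 ⇐ cupressic acid 14 by 1,3-transposition of the allylic oxygen from C13 to C15.
3. 14 ⇐ bicyclic keto ester 9 by C3 deoxygenation, reductive release of the auxiliary and re-oxidation of C19.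
4. 9 ⇐ acyclic keto ester 8: one oxidative radical cascade closes ring A first (C4–C5), then ring B (C9–C10), under control of an 8-phenylmenthyl ester.
5. 8 ⇐ (E)-nerolidol 1 (allylic oxidation, bromide 3) + keto ester 6 (from ethyl 2-methylacetoacetate 4 and 8-phenylmenthol 5, which is recovered in step 7).

Assumption: the (1R,2S,5R)-8-phenylmenthyl ester steers the cyclization to the normal 5α,10β series, as recalled for related aryl-terminated cases; if the sense is opposite, the enantiomeric auxiliary is used in step 3 and nothing else changes.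

Compounds 9 to 14 are carried as mixtures of C13 epimers; that centre is destroyed in step 9.

Step 1
Reactants: 1 (E)-nerolidol (racemic)
Product: 2 (2E,6E)-2,6,10-trimethyldodeca-2,6,11-triene-1,10-diol
Conditions: SeO2 (0.3 equiv), t-BuOOH (70% aq, 2.5 equiv), salicylic acid (0.1 equiv), CH2Cl2, 0 °C to rt
Reagents that add atoms: tert-butyl hydroperoxide, CC(C)(C)OO
Why: Riley-type allylic oxidation (ene reaction, then [2,3]-sigmatropic shift) attacks the E-methyl of the terminal trisubstituted alkene in preference to the internal alkene and the vinyl carbinol, and the alkene stays E.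

Step 2
Reactants: 2 (2E,6E)-2,6,10-trimethyldodeca-2,6,11-triene-1,10-diol
Product: 3 (6E,10E)-12-bromo-3,7,11-trimethyldodeca-1,6,10-trien-3-ol
Conditions: CBr4 (1.2 equiv), PPh3 (1.2 equiv), CH2Cl2, −20 °C
Reagents that add atoms: carbon tetrabromide, BrC(Br)(Br)Br
Why: the Appel reaction converts only the primary allylic alcohol at low temperature (the hindered tertiary allylic alcohol is inert) and the SN2 displacement keeps the E geometry.

Step 3
Reactants: 4 ethyl 2-methyl-3-oxobutanoate; 5 (−)-8-phenylmenthol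
Product: 6 (−)-8-phenylmenthyl 2-methyl-3-oxobutanoate
Conditions: DMAP (0.2 equiv), toluene, 110 °C, 4 Å sieves (ethanol removed)
Reagents that add atoms: none
Why: DMAP-catalysed transesterification of an enolisable β-keto ester (through the acyl ketene) attaches the chiral alcohol, and no stereocentre of the route is set because C2 stays epimerisable.

Step 4
Reactants: 6 (−)-8-phenylmenthyl 2-methyl-3-oxobutanoate; 3 (6E,10E)-12-bromo-3,7,11-trimethyldodeca-1,6,10-trien-3-ol
Product: 8 (−)-8-phenylmenthyl (6E,10E)-14-hydroxy-2,6,10,14-tetramethyl-3-oxohexadeca-6,10,15-trienoate, via dianion 7 (not isolated)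
Conditions: 6 (2.2 equiv), lithium diisopropylamide (4.4 equiv), THF, 0 °C; then 3 (1.0 equiv), −78 to 0 °C; aq NH4Cl (excess 6 recovered)
Reagents that add atoms: none
Why: Weiler dianion alkylation, in which the more reactive terminal carbanion displaces the allylic bromide by SN2 with retention of alkene geometry while the second equivalent of dianion deprotonates the free hydroxyl.

Step 5
Reactants: 8 (−)-8-phenylmenthyl (6E,10E)-14-hydroxy-2,6,10,14-tetramethyl-3-oxohexadeca-6,10,15-trienoate
Product: 9 (−)-8-phenylmenthyl 13-hydroxy-3-oxolabda-8(17),14-dien-19-oate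
Conditions: Mn(OAc)3·2H2O (2.2 equiv), Cu(OAc)2·H2O (1.0 equiv), degassed AcOH (0.05 M), 25 °C; major ring diastereomer separated by chromatography
Reagents that add atoms: none
Why: manganese triacetate-mediated oxidative radical bicyclization (chair–chair, 6-endo then 6-endo) closes ring A then ring B; the phenyl group of the auxiliary shields one face of the keto-ester radical so that C4 (ester axial, cis to the C10 methyl), C5, C10 and C9 form as one major trans-fused diastereomer, and Cu(OAc)2 turns the tertiary C8 radical into mainly the exocyclic alkene by β-hydride elimination while the monosubstituted vinyl group is too poor an acceptor to join the cascade.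

Step 6
Reactants: 9 (−)-8-phenylmenthyl 13-hydroxy-3-oxolabda-8(17),14-dien-19-oate
Product: 11 (−)-8-phenylmenthyl 13-hydroxylabda-8(17),14-dien-19-oate, via tosylhydrazone 10 (not isolated)
Conditions: TsNHNH2 (1.5 equiv), EtOH, AcOH (cat.), 78 °C; then catecholborane (3 equiv), CHCl3, 0 °C to rt; NaOAc·3H2O, 60 °C
Reagents that add atoms: none
Why: Kabalka deoxygenation (hydroboration of the hydrazone C=N, then loss of sulfinate and N2) removes the C3 carbonyl under mild non-basic conditions that spare the ester, both alkenes and the tertiary alcohol, and no stereocentre is touched.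

Step 7
Reactants: 11 (−)-8-phenylmenthyl 13-hydroxylabda-8(17),14-dien-19-oate
Product: 12 labda-8(17),14-diene-13,19-diol
Conditions: LiAlH4 (4 equiv), THF, 66 °C; Fieser work-up; 5 recovered
Reagents that add atoms: none
Why: hydride reduction of the hindered axial ester gives the C19 primary alcohol and releases the auxiliary for reuse without changing any stereocentre.

Step 8
Reactants: 12 labda-8(17),14-diene-13,19-diol
Product: 14 13-hydroxylabda-8(17),14-dien-19-oic acid (cupressic acid and its 13-epimer), via aldehyde 13 (not isolated)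
Conditions: Dess–Martin periodinane (1.3 equiv), NaHCO3, CH2Cl2, 0 °C to rt; then NaClO2, NaH2PO4, 2-methyl-2-butene, t-BuOH/H2O, rt
Reagents that add atoms: sodium chlorite, [Na+].[O-]Cl=O
Why: Dess–Martin oxidation then Pinnick oxidation converts the only primary alcohol into the acid, the tertiary allylic alcohol cannot be oxidised, and 2-methyl-2-butene keeps hypochlorite away from the alkenes.

Step 9
Reactants: 14 13-hydroxylabda-8(17),14-dien-19-oic acid
Product: 16 (13E)-15-hydroxylabda-8(17),13-dien-19-oic acid (isocupressic acid), via bis-silyl derivative 15 (not isolated)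
Conditions: Ph3SiOReO3 (5 mol %), N,O-bis(trimethylsilyl)acetamide (3 equiv), Et2O, −50 to 0 °C; then MeOH, citric acid (cat.), rt; E isomer separated on AgNO3–silica, Z isomer recycled
Reagents that add atoms: none
Why: heptavalent rhenium-oxo catalysed 1,3-transposition ([3,3]-sigmatropic shift of the allyl perrhenate through a chair) moves the oxygen from C13 to C15 and is driven by silylation of the less hindered primary alcohol; the E isomer should predominate only moderately (estimated about 3:1), which is why the isomers are separated here.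

Step 10
Reactants: 16 (13E)-15-hydroxylabda-8(17),13-dien-19-oic acid
Product: 18 (13E)-8α,15-dihydroxylabd-13-en-19-oic acid, via organomercurial 17 (not isolated)
Conditions: Hg(OAc)2 (1.05 equiv), THF/H2O (1:1), rt; then NaOH (3 M), NaBH4, 0 °C
Reagents that add atoms: water, O
Why: Markovnikov oxymercuration–demercuration forms the C8–O bond; the 1,1-disubstituted exocyclic alkene reacts much faster than the trisubstituted allylic-alcohol alkene, and water is expected to attack C8 from the equatorial α side, away from the axial C10 methyl, to set the 8α-hydroxy-8β-methyl centre.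

Step 11
Reactants: 18 (13E)-8α,15-dihydroxylabd-13-en-19-oic acid
Product: 21 8α,15-dihydroxy-14-oxolabd-13(16)-en-19-oic acid (target), via hydroperoxide 19 (not isolated), via peroxyimidate 20 (not isolated)
Conditions: O2, tetraphenylporphyrin (1 mol %), white LEDs, CH2Cl2, 0 °C; then Cl3CCN (1.5 equiv), Et3N (2.5 equiv), 0 °C to rt
Reagents that add atoms: oxygen, O=O
Why: Proposed new method: a one-flask Schenck ene reaction and nitrile-activated Kornblum–DeLaMare dehydration, in which singlet oxygen bonds to C14 and abstracts hydrogen from the C16 methyl that is cis to the hydroxymethyl group (cis effect plus hydroxyl direction) so the alkene moves to C13=C16, after which the hydroperoxide (an α-effect nucleophile of pKa near 12, far more reactive than the alcohols under Et3N) adds to Cl3CCN and the peroxyimidate undergoes base-induced E2 at the allylic C14–H with loss of trichloroacetamide to give the ketone with the free alcohols and the acid untouched; the closest known chemistry is the singlet-oxygen ene reaction followed by Ac2O/pyridine Kornblum–DeLaMare dehydration, together with Payne-type addition of hydroperoxide to nitriles.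

**Compound list**
1 | (E)-nerolidol, racemic, (6E)-3,7,11-trimethyldodeca-1,6,10-trien-3-ol | CC(C)=CCC/C(C)=C/CCC(C)(O)C=C | starting material
2 | (2E,6E)-2,6,10-trimethyldodeca-2,6,11-triene-1,10-diol | OC/C(C)=C/CC/C(C)=C/CCC(C)(O)C=C | intermediate
3 | (6E,10E)-12-bromo-3,7,11-trimethyldodeca-1,6,10-trien-3-ol | BrC/C(C)=C/CC/C(C)=C/CCC(C)(O)C=C | intermediate
4 | ethyl 2-methyl-3-oxobutanoate | CCOC(=O)C(C)C(C)=O | starting material
5 | (−)-8-phenylmenthol, (1R,2S,5R)-5-methyl-2-(2-phenylpropan-2-yl)cyclohexan-1-ol | CC(C)(c1ccccc1)[C@@H]1CC[C@@H](C)C[C@H]1O | starting material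
6 | (−)-8-phenylmenthyl 2-methyl-3-oxobutanoate (C2 epimers) | CC(=O)C(C)C(=O)O[C@@H]1C[C@H](C)CC[C@H]1C(C)(C)c1ccccc1 | intermediate
7 | dilithium dianion of 6 | [Li+].[Li+].C=C([O-])C(C)=C([O-])O[C@@H]1C[C@H](C)CC[C@H]1C(C)(C)c1ccccc1 | intermediate
8 | (−)-8-phenylmenthyl (6E,10E)-14-hydroxy-2,6,10,14-tetramethyl-3-oxohexadeca-6,10,15-trienoate (C2 and C14 epimers) | CC(C(=O)CC/C(C)=C/CC/C(C)=C/CCC(C)(O)C=C)C(=O)O[C@@H]1C[C@H](C)CC[C@H]1C(C)(C)c1ccccc1 | intermediate
9 | (−)-8-phenylmenthyl 13-hydroxy-3-oxolabda-8(17),14-dien-19-oate (4β-ester, 5α-H, 9α-H, 10β-methyl; C13 epimers) | C=CC(C)(O)CC[C@@H]1[C@@]2(C)CCC(=O)[C@](C)(C(=O)O[C@@H]3C[C@H](C)CC[C@H]3C(C)(C)c4ccccc4)[C@@H]2CCC1=C | intermediate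
10 | 3-(4-methylbenzenesulfonyl)hydrazone of 9 | C=CC(C)(O)CC[C@@H]1[C@@]2(C)CCC(=NNS(=O)(=O)c4ccc(C)cc4)[C@](C)(C(=O)O[C@@H]3C[C@H](C)CC[C@H]3C(C)(C)c5ccccc5)[C@@H]2CCC1=C | intermediate
11 | (−)-8-phenylmenthyl 13-hydroxylabda-8(17),14-dien-19-oate | C=CC(C)(O)CC[C@@H]1[C@@]2(C)CCC[C@](C)(C(=O)O[C@@H]3C[C@H](C)CC[C@H]3C(C)(C)c4ccccc4)[C@@H]2CCC1=C | intermediate
12 | labda-8(17),14-diene-13,19-diol | C=CC(C)(O)CC[C@@H]1[C@@]2(C)CCC[C@](C)(CO)[C@@H]2CCC1=C | intermediate
13 | 13-hydroxylabda-8(17),14-dien-19-al | C=CC(C)(O)CC[C@@H]1[C@@]2(C)CCC[C@](C)(C=O)[C@@H]2CCC1=C | intermediate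
14 | 13-hydroxylabda-8(17),14-dien-19-oic acid (cupressic acid and its 13-epimer) | C=CC(C)(O)CC[C@@H]1[C@@]2(C)CCC[C@](C)(C(=O)O)[C@@H]2CCC1=C | intermediate
15 | trimethylsilyl (13E)-15-(trimethylsilyloxy)labda-8(17),13-dien-19-oate | C[Si](C)(C)OC/C=C(\C)CC[C@@H]1[C@@]2(C)CCC[C@](C)(C(=O)O[Si](C)(C)C)[C@@H]2CCC1=C | intermediate
16 | (13E)-15-hydroxylabda-8(17),13-dien-19-oic acid (isocupressic acid) | OC/C=C(\C)CC[C@@H]1[C@@]2(C)CCC[C@](C)(C(=O)O)[C@@H]2CCC1=C | intermediate
17 | (13E)-17-(acetoxymercurio)-8α,15-dihydroxylabd-13-en-19-oic acid | OC/C=C(\C)CC[C@@H]1[C@@]2(C)CCC[C@](C)(C(=O)O)[C@@H]2CC[C@@]1(C[Hg]OC(C)=O)O | intermediate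
18 | (13E)-8α,15-dihydroxylabd-13-en-19-oic acid | OC/C=C(\C)CC[C@@H]1[C@@]2(C)CCC[C@](C)(C(=O)O)[C@@H]2CC[C@@]1(C)O | intermediate
19 | 14-hydroperoxy-8α,15-dihydroxylabd-13(16)-en-19-oic acid (C14 epimers) | C=C(CC[C@@H]1[C@@]2(C)CCC[C@](C)(C(=O)O)[C@@H]2CC[C@@]1(C)O)C(OO)CO | intermediate
20 | 8α,15-dihydroxy-14-(2,2,2-trichloroethanimidoylperoxy)labd-13(16)-en-19-oic acid | C=C(CC[C@@H]1[C@@]2(C)CCC[C@](C)(C(=O)O)[C@@H]2CC[C@@]1(C)O)C(CO)OOC(=N)C(Cl)(Cl)Cl | intermediate
21 | 8α,15-dihydroxy-14-oxolabd-13(16)-en-19-oic acid (CNP0196657.1) | C=C(CC[C@@H]1[C@@]2(C)CCC[C@](C)(C(=O)O)[C@@H]2CC[C@@]1(C)O)C(=O)CO | target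

**Step count and risks**
Total steps: 11. Longest linear sequence: 10 (steps 1, 2 and 4 to 11; step 3 is the side branch).

The three steps most likely to fail:

(a) Step 5, the radical bicyclization. The risks are a low yield, imperfect facial control by the auxiliary, endocyclic alkene isomers, and capture of the C8 radical by the free C13 hydroxyl. The fallback uses known chemistry, sets out from 8 and comes back at 9. Compound 8 is brominated at C2 (NaH, then N-bromosuccinimide, THF, −78 °C) to the α-bromo keto ester F1. Bromine atom-transfer radical bicyclization (Et3B, air, Mg(ClO4)2, toluene, −78 °C; Lewis-acid chelation keeps the auxiliary-controlled face) gives the C8 tertiary bromide F2. Elimination with DBU (toluene, 80 °C) and separation of the exocyclic isomer returns 9.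

(b) Step 9, the 1,3-transposition. The risks are a poor E/Z ratio and ionisation of the tertiary allylic alcohol. The fallback sets out from 14 and comes back at 16. Compound 14 is acetylated at the tertiary alcohol (Ac2O, Et3N, DMAP, CH2Cl2, 40 °C; NaHCO3 work-up) to the tertiary acetate F3. A [3,3] acetate shift catalysed by divalent palladium (PdCl2(MeCN)2, 5 mol %, THF, rt) gives the primary E-acetate F4, which is separated from its Z isomer. Methanolysis (K2CO3, MeOH, rt) returns 16.

(c) Step 11, the proposed new one-flask ene reaction and dehydration. The risks are incomplete selection between the hydroperoxide and the alcohols, and base sensitivity of the α-methylene ketone. The fallback uses known chemistry, sets out from 18 and comes back at 21. Photooxygenation as in step 11 gives hydroperoxide 19, which is reduced in the same flask with PPh3 to the 14,15-diol F5. Selective oxidation of the allylic secondary alcohol with activated MnO2 (CH2Cl2, rt) gives 21.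

**Further compounds**
F1 | step 5 | (−)-8-phenylmenthyl (6E,10E)-2-bromo-14-hydroxy-2,6,10,14-tetramethyl-3-oxohexadeca-6,10,15-trienoate | CC(Br)(C(=O)CC/C(C)=C/CC/C(C)=C/CCC(C)(O)C=C)C(=O)O[C@@H]1C[C@H](C)CC[C@H]1C(C)(C)c1ccccc1
F2 | step 5 | (−)-8-phenylmenthyl 8-bromo-13-hydroxy-3-oxolabd-14-en-19-oate | C=CC(C)(O)CC[C@@H]1[C@@]2(C)CCC(=O)[C@](C)(C(=O)O[C@@H]3C[C@H](C)CC[C@H]3C(C)(C)c4ccccc4)[C@@H]2CCC1(C)Br
F3 | step 9 | 13-acetoxylabda-8(17),14-dien-19-oic acid | C=CC(C)(OC(C)=O)CC[C@@H]1[C@@]2(C)CCC[C@](C)(C(=O)O)[C@@H]2CCC1=C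
F4 | step 9 | (13E)-15-acetoxylabda-8(17),13-dien-19-oic acid | CC(=O)OC/C=C(\C)CC[C@@H]1[C@@]2(C)CCC[C@](C)(C(=O)O)[C@@H]2CCC1=C
F5 | step 11 | 8α,14,15-trihydroxylabd-13(16)-en-19-oic acid | C=C(CC[C@@H]1[C@@]2(C)CCC[C@](C)(C(=O)O)[C@@H]2CC[C@@]1(C)O)C(O)CO
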